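**Plan**
Numbering: O1, C2 (aryl), C3 (CH2OH), C4 (3,4,5-trimethoxybenzyl), C5. The exocyclic CH2 on C4 is bonded to the ring on one side and to an arene on the other, so O1–C5–C4–CH2 is a masked O-allyl group. C3 carries a carbon that can be an ester and so stabilise a radical at C3.
Cuts: CH2OH goes back to CO2Et. Then C3–C4 and CH2–aryl are cut together, opening the ring to an α-bromo-β-allyloxy ester and an arylzinc. Then C–Br, O–allyl and the carbinol C–H are removed, back to an aroylacetate.
Forward: three steps prepare the open chain and one step makes the arylzinc. The only ring closes 5-exo in the nickel cascade, and ester reduction ends the route.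
Stereochemistry: C2 comes from catalytic asymmetric hydrogenation. C3 and C4 are relayed from C2 in the cyclisation (2,3-trans, 3,4-cis). The C–Br centre is lost in the radical and needs no control.

Key step: step 5

Remark on the chemistry: the bromine-bearing carbon of the cyclisation precursor is written without a descriptor, since bromination should give both epimers and both lead to the same planar radical.

**Step 1**
Reactants: 1 ethyl 3-oxo-3-(3,4,5-trimethoxyphenyl)propanoate
Product: 2 ethyl (3S)-3-hydroxy-3-(3,4,5-trimethoxyphenyl)propanoate
Conditions: [RuCl(p-cymene)((R)-SEGPHOS)]Cl (0.2 mol %), H2 (30 bar), EtOH, 50 °C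
Reagents that add atoms: none
Why: Noyori asymmetric hydrogenation of a β-keto ester: the ketone is held on ruthenium through ester chelation and the (R)-configured, narrow-angle biaryl diphosphine (a ligand class that serves aroylacetates well) admits hydride to one face only, the same spatial sense that turns acetoacetates into (R)-3-hydroxybutanoates and here, with aryl outranking CH2CO2Et, is named S, which sets the future C2.

**Step 2**
Reactants: 2 ethyl (3S)-3-hydroxy-3-(3,4,5-trimethoxyphenyl)propanoate; 3 allyl 2,2,2-trichloroacetimidate
Product: 4 ethyl (3S)-3-(allyloxy)-3-(3,4,5-trimethoxyphenyl)propanoate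
Conditions: 3 (1.8 equiv), TfOH (5 mol %), cyclohexane–CH2Cl2 2:1, 0 °C → rt
Reagents that add atoms: none
Why: Acid-catalysed trichloroacetimidate O-alkylation delivers allyl to the hydroxyl oxygen without any base, so retro-aldol cleavage and β-elimination are avoided and the C–O bond at the stereocentre stays intact, the small acid charge, the low temperature and the destabilising β-ester keeping the benzylic position from ionising.

**Step 3**
Reactants: 4 ethyl (3S)-3-(allyloxy)-3-(3,4,5-trimethoxyphenyl)propanoate
Product: 6 ethyl (3R)-3-(allyloxy)-2-bromo-3-(3,4,5-trimethoxyphenyl)propanoate (both C2 epimers), via silyl ketene acetal 5 (not isolated)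
Conditions: TMSCl (1.5 equiv), LDA (1.15 equiv, added last), THF, −78 °C; then NBS (1.1 equiv), −78 → −30 °C
Reagents that add atoms: chlorotrimethylsilane, C[Si](C)(C)Cl (retained only in 5); N-bromosuccinimide, O=C1CCC(=O)N1Br
Why: Ester enolisation under in situ silylation followed by electrophilic bromination of the silyl ketene acetal: trapping the lithium enolate as it forms keeps its lifetime too short for E1cB loss of allyloxide, the ketene acetal outruns the allyl double bond and the arene for NBS at low temperature, and the new C–Br centre needs no control because the radical of step 5 erases it (the benzylic descriptor changes from S to R only because CHBr outranks aryl).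

**Step 4**
Reactants: 7 5-bromo-1,2,3-trimethoxybenzene
Product: 9 (3,4,5-trimethoxyphenyl)zinc bromide (titrated THF solution), via arylmagnesium bromide 8 (not isolated)
Conditions: Mg turnings (crystal of iodine), THF, 45 °C; solution cannulated off residual Mg; ZnBr2 (1.05 equiv), THF, 0 °C → rt
Reagents that add atoms: magnesium, [Mg] (retained only in 8); zinc dibromide, Br[Zn]Br
Why: Grignard formation and transmetalation to zinc give a mild aryl donor that tolerates the ester of 6, and this preparation leaves neither zinc metal nor an alkyl halide in the solution, either of which could divert 6 into a Reformatsky-type enolate or compete for nickel.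

**Step 5**
Reactants: 6 ethyl (3R)-3-(allyloxy)-2-bromo-3-(3,4,5-trimethoxyphenyl)propanoate; 9 (3,4,5-trimethoxyphenyl)zinc bromide
Product: 12 ethyl (2S,3S,4R)-4-(3,4,5-trimethoxybenzyl)-2-(3,4,5-trimethoxyphenyl)tetrahydrofuran-3-carboxylate, via α-ester radical 10 (not isolated), via cyclised primary radical 11 (not isolated)
Conditions: NiBr2·glyme (5 mol %), 2,2':6',2''-terpyridine (6 mol %), 9 (1.6 equiv), THF–NMP 1:1, 0.05 M in 6, 0 °C → rt
Reagents that add atoms: none
Why: Reduction of NiBr2·glyme/terpyridine by 9 gives a terpyridine aryl nickel species in the monovalent state that abstracts bromine from either epimer of 6; the planar radical 10 adds to the allyl double bond to form C3–C4, and radical 11 combines with the divalent aryl nickel bromide to a trivalent alkyl(aryl)nickel, which reductively eliminates the CH2–aryl bond before transmetalation with 9 restarts the cycle. The closest known reaction type is the nickel-catalysed tandem radical cyclisation/Negishi arylation (alkene 1,2-dicarbofunctionalisation) of halides tethered to an O-allyl group, together with the nickel-catalysed alkylarylation of alkenes by α-halo carbonyl compounds and arylzinc reagents. The tetrahydrofuran, the only ring formed, closes in the 5-exo-trig mode, which the short C–O bonds of the 3-oxa-5-hexenyl chain favour over 6-endo. Both new stereocentres are governed by C2: in the chair-like transition state its aryl group sits pseudo-equatorial, so the alkene is attacked on the face that puts the new CH2 at C4 trans to the aryl, while the ester on the radical carbon turns away from the aryl (C3, 2,3-trans) and thereby ends cis to that CH2, in line with the usual 1,5-cis preference of 1-substituted hexenyl radicals. The step needs ring closure to beat bimolecular capture of 10 by nickel (direct α-arylation, or a nickel enolate that expels allyloxide); closure is unimolecular and fast for an electrophilic radical facing an unhindered terminal alkene, so low nickel loading and dilution secure it. Control at C4 is expected to be the weaker of the two, and any 3,4-trans isomer would be removed by chromatography at this stage.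

**Step 6**
Reactants: 12 ethyl (2S,3S,4R)-4-(3,4,5-trimethoxybenzyl)-2-(3,4,5-trimethoxyphenyl)tetrahydrofuran-3-carboxylate
Product: 13 [(2S,3R,4R)-4-(3,4,5-trimethoxybenzyl)-2-(3,4,5-trimethoxyphenyl)tetrahydrofuran-3-yl]methanol
Conditions: LiAlH4 (1.5 equiv), THF, 0 °C; H2O/aq NaOH work-up
Reagents that add atoms: none
Why: Hydride reduction of an ester to the primary alcohol with LiAlH4 is much faster than enolisation at 0 °C, so C3 keeps its configuration (its descriptor changes from S to R only because CH2OH ranks below C2), and the aryl methyl ethers and the cyclic ether are inert.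

**Compound list**
1 | ethyl 3-oxo-3-(3,4,5-trimethoxyphenyl)propanoate | CCOC(=O)CC(=O)c1cc(OC)c(OC)c(OC)c1 | starting material
2 | ethyl (3S)-3-hydroxy-3-(3,4,5-trimethoxyphenyl)propanoate | O[C@H](c1cc(OC)c(OC)c(OC)c1)CC(=O)OCC | intermediate
3 | allyl 2,2,2-trichloroacetimidate | C=CCOC(=N)C(Cl)(Cl)Cl | starting material
4 | ethyl (3S)-3-(allyloxy)-3-(3,4,5-trimethoxyphenyl)propanoate | C=CCO[C@H](c1cc(OC)c(OC)c(OC)c1)CC(=O)OCC | intermediate
5 | {[(3S)-3-(allyloxy)-1-ethoxy-3-(3,4,5-trimethoxyphenyl)prop-1-en-1-yl]oxy}trimethylsilane, alkene geometry immaterial (not isolated) | C=CCO[C@H](c1cc(OC)c(OC)c(OC)c1)C=C(OCC)O[Si](C)(C)C | intermediate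
6 | ethyl (3R)-3-(allyloxy)-2-bromo-3-(3,4,5-trimethoxyphenyl)propanoate, both C2 epimers | C=CCO[C@H](c1cc(OC)c(OC)c(OC)c1)C(Br)C(=O)OCC | intermediate
7 | 5-bromo-1,2,3-trimethoxybenzene | COc1cc(Br)cc(OC)c1OC | starting material
8 | (3,4,5-trimethoxyphenyl)magnesium bromide (not isolated) | COc1cc([Mg]Br)cc(OC)c1OC | intermediate
9 | (3,4,5-trimethoxyphenyl)zinc bromide | COc1cc([Zn]Br)cc(OC)c1OC | intermediate
10 | (3S)-3-(allyloxy)-1-ethoxy-1-oxo-3-(3,4,5-trimethoxyphenyl)propan-2-yl radical (not isolated) | C=CCO[C@H](c1cc(OC)c(OC)c(OC)c1)[CH]C(=O)OCC | intermediate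
11 | [(2S,3S,4R)-3-(ethoxycarbonyl)-2-(3,4,5-trimethoxyphenyl)tetrahydrofuran-4-yl]methyl radical (not isolated) | [CH2][C@H]1CO[C@H](c2cc(OC)c(OC)c(OC)c2)[C@H]1C(=O)OCC | intermediate
12 | ethyl (2S,3S,4R)-4-(3,4,5-trimethoxybenzyl)-2-(3,4,5-trimethoxyphenyl)tetrahydrofuran-3-carboxylate (2,3-trans, 3,4-cis) | COc1cc(C[C@H]2CO[C@H](c3cc(OC)c(OC)c(OC)c3)[C@H]2C(=O)OCC)cc(OC)c1OC | intermediate
13 | [(2S,3R,4R)-4-(3,4,5-trimethoxybenzyl)-2-(3,4,5-trimethoxyphenyl)tetrahydrofuran-3-yl]methanol | COc1cc(C[C@H]2CO[C@H](c3cc(OC)c(OC)c(OC)c3)[C@H]2CO)cc(OC)c1OC | target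

Total step count: 6.
Longest linear sequence: 5 steps (1 → 2 → 4 → 6 → 12 → 13). Step 4 is a one-step side branch.

**Steps most likely to fail**

Step 5. Nickel may intercept the α-ester radical before it has cyclised, leading to α-arylation or to enolate formation followed by expulsion of allyloxide. The two alkene faces may also be poorly differentiated. The fallback uncouples ring closure from arylation. Setting out from 6, a copper-catalysed atom-transfer radical cyclisation of the Kharasch type is run with no aryl metal in the flask (CuBr 5 mol %, tris(2-pyridylmethyl)amine 5 mol %, ascorbic acid 10 mol %, MeCN, 40 °C). It forms C3–C4 by the same 5-exo closure and hands bromine back to the primary radical, giving ethyl (2S,3S,4R)-4-(bromomethyl)-2-(3,4,5-trimethoxyphenyl)tetrahydrofuran-3-carboxylate F1, which can be freed of its C4 epimer at this point. A nickel-catalysed alkyl–aryl Negishi coupling of this primary bromide with 9 (NiBr2·glyme, terpyridine, THF–NMP, rt) then makes the CH2–aryl bond and rejoins the route at 12.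

Step 3. The lithium enolate may lose allyloxide by E1cB elimination faster than it is silylated. The fallback installs the halogen before the carbinol and the ether exist, where enolisation is easy and no leaving group is present.
- Setting out from 1, SO2Cl2 (CH2Cl2, 0 °C) gives ethyl 2-chloro-3-oxo-3-(3,4,5-trimethoxyphenyl)propanoate F2.
- Hydrogenation with the catalyst of step 1 (H2, CH2Cl2–EtOH, 50 °C) is a dynamic kinetic resolution of the labile α-centre in which the ligand again fixes the carbinol. It gives ethyl (3R)-2-chloro-3-hydroxy-3-(3,4,5-trimethoxyphenyl)propanoate F3. The carbinol has the same spatial arrangement as in 2, and the descriptor differs only because CHCl outranks aryl.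
- O-allylation with 3 under the conditions of step 2 gives ethyl (3R)-3-(allyloxy)-2-chloro-3-(3,4,5-trimethoxyphenyl)propanoate F4.
- F4 takes the place of 6 in step 5, with NaI (20 mol %) as halide-exchange promoter, and the route is rejoined at 12.

Step 2. The acid may ionise the electron-rich benzylic C–O bond, eroding enantiopurity or causing elimination, and the imidate may rearrange to its N-allyl amide before it is consumed. The fallback transfers allyl under neutral conditions through a π-allyl complex. Setting out from 2, allyl chloroformate and pyridine (CH2Cl2, 0 °C) give ethyl (3S)-3-{[(allyloxy)carbonyl]oxy}-3-(3,4,5-trimethoxyphenyl)propanoate F5. Zerovalent palladium (Pd(PPh3)4 5 mol %, THF, 65 °C) ionises the allyl carbonate, CO2 is lost and the alkoxide recombines with the π-allyl cation (decarboxylative Tsuji–Trost etherification). The C–O bond at the stereocentre is never touched, and the route is rejoined at 4.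

**Further compounds**
F1 | step 5 | ethyl (2S,3S,4R)-4-(bromomethyl)-2-(3,4,5-trimethoxyphenyl)tetrahydrofuran-3-carboxylate | BrC[C@H]1CO[C@H](c2cc(OC)c(OC)c(OC)c2)[C@H]1C(=O)OCC
F2 | step 3 | ethyl 2-chloro-3-oxo-3-(3,4,5-trimethoxyphenyl)propanoate (racemic, labile α-centre) | CCOC(=O)C(Cl)C(=O)c1cc(OC)c(OC)c(OC)c1
F3 | step 3 | ethyl (3R)-2-chloro-3-hydroxy-3-(3,4,5-trimethoxyphenyl)propanoate (C2 immaterial) | O[C@H](c1cc(OC)c(OC)c(OC)c1)C(Cl)C(=O)OCC
F4 | step 3 | ethyl (3R)-3-(allyloxy)-2-chloro-3-(3,4,5-trimethoxyphenyl)propanoate (C2 immaterial) | C=CCO[C@H](c1cc(OC)c(OC)c(OC)c1)C(Cl)C(=O)OCC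
F5 | step 2 | ethyl (3S)-3-{[(allyloxy)carbonyl]oxy}-3-(3,4,5-trimethoxyphenyl)propanoate | C=CCOC(=O)O[C@H](c1cc(OC)c(OC)c(OC)c1)CC(=O)OCC
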